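**Retrosynthetic overview**
1. Target 16 ⇐ diethyl ester acetonide 14 (acetonide hydrolysis, then saponification).
2. 14 ⇐ acid 4 + phosphonoacrylate 9 + aldehyde 12: light-driven decarboxylative radical addition forms the CH2–CH2 bond next to the carbinol, then HWE olefination in the same flask forms the first E-alkene.
3. 12 ⇐ 3,3-dimethoxypropanoic acid 8 + 9 + 3-(furan-3-yl)propanal 7 by the same coupling (second E-alkene); 7 ⇐ 3-bromofuran 5 + allyl alcohol 6 (Heck).
4. 4 ⇐ (R)-α-hydroxy-γ-butyrolactone 1, which carries the only stereocentre, by MeMgBr addition, acetonide formation and oxidation.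
5. Rings: the furan is bought and no skeletal ring is made; only the temporary dioxolane is closed (step 2) and opened again (step 7).

Assumption: 1 (sold; made industrially from D-malic acid), 8 and 9 are bought as such; the target is the (R)-diol with both alkenes E, as drawn.

**Route**

Step 1
Reactants: 1 (3R)-3-hydroxyoxolan-2-one
Product: 2 (3R)-4-methylpentane-1,3,4-triol
Conditions: MeMgBr (3.5 equiv), THF, 0 °C to rt; aqueous quench
Reagents that add atoms: methylmagnesium bromide, C[Mg]Br
Why: Double Grignard addition to the lactone carbonyl (the first equivalent only deprotonates the OH) gives the tertiary carbinol, and the bought (R)-centre is not epimerised because its magnesium alkoxide suppresses enolisation.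

Step 2
Reactants: 2 (3R)-4-methylpentane-1,3,4-triol
Product: 3 2-[(4R)-2,2,5,5-tetramethyl-1,3-dioxolan-4-yl]ethan-1-ol
Conditions: 2,2-dimethoxypropane (1.5 equiv), TsOH·H2O (2 mol %), acetone, rt; Et3N
Reagents that add atoms: 2,2-dimethoxypropane, COC(C)(C)OC
Why: Thermodynamic ketalisation prefers the five-membered dioxolane on the vicinal sec/tert diol (gem-dimethyl effect) over the six-membered 1,3-dioxane, leaving the primary OH free and the stereocentre untouched.

Step 3
Reactants: 3 2-[(4R)-2,2,5,5-tetramethyl-1,3-dioxolan-4-yl]ethan-1-ol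
Product: 4 2-[(4R)-2,2,5,5-tetramethyl-1,3-dioxolan-4-yl]acetic acid
Conditions: TEMPO (0.2 equiv), PhI(OAc)2 (2.2 equiv), MeCN/H2O 1:1, rt
Reagents that add atoms: water, O
Why: TEMPO/PhI(OAc)2 (Epp–Widlanski) oxidation takes the primary alcohol through the aldehyde hydrate to the acid under near-neutral conditions that keep the acetonide and the β-alkoxy stereocentre intact.

Step 4
Reactants: 5 3-bromofuran; 6 prop-2-en-1-ol (allyl alcohol)
Product: 7 3-(furan-3-yl)propanal
Conditions: Pd(OAc)2 (5 mol %), n-Bu4NCl (1 equiv), NaHCO3 (2.5 equiv), DMF, 80 °C, sealed tube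
Reagents that add atoms: none
Why: Heck–Jeffery arylation of allyl alcohol: carbopalladation at the terminal carbon and β-hydride elimination toward the carbinol give the enol, which tautomerises to the 3-arylpropanal.

Step 5
Reactants: 8 3,3-dimethoxypropanoic acid; 9 ethyl 2-(diethoxyphosphoryl)prop-2-enoate; 7 3-(furan-3-yl)propanal
Product: 12 ethyl (2E)-5-(furan-3-yl)-2-(3-oxopropyl)pent-2-enoate, via Giese phosphonate 10 (not isolated), via acetal enoate 11 (not isolated)
Conditions: (i) 8 (1.3 equiv), 9 (1.0 equiv), 9-mesityl-3,6-di-tert-butyl-10-phenylacridinium BF4 (3 mol %), Cs2CO3 (0.2 equiv), MeCN, 450 nm LEDs, rt, Ar; (ii) LEDs off, LiCl (2 equiv), DBU (2 equiv), 7 (0.9 equiv), 0 °C to rt; (iii) 1 M HCl/THF, rt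
Reagents that add atoms: water, O
Why: Proposed new method: a one-pot photodecarboxylative Giese/Horner–Wadsworth–Emmons three-component alkylative olefination, in which the excited acridinium oxidises the carboxylate of 8, the nucleophilic primary radical left after CO2 loss adds to the CH2 terminus of the gem-diactivated alkene 9, the electrophilic α-phosphono ester radical is reduced by the acridinyl radical (radical–polar crossover) to phosphonate 10, and the Li-chelated anion of 10 then olefinates 7 under reversible Masamune–Roush conditions to give the E-alkene (expected E/Z about 8:1 or better, minor isomer removed by chromatography) before the acid work-up unmasks the aldehyde; the closest known reaction types are photoredox decarboxylative Giese additions to alkylidene malonates and the ionic tandem Michael/HWE of 2-phosphonoacrylates.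

Step 6
Reactants: 4 2-[(4R)-2,2,5,5-tetramethyl-1,3-dioxolan-4-yl]acetic acid; 9 ethyl 2-(diethoxyphosphoryl)prop-2-enoate; 12 ethyl (2E)-5-(furan-3-yl)-2-(3-oxopropyl)pent-2-enoate
Product: 14 diethyl (2E,6E)-6-[3-(furan-3-yl)propylidene]-2-{2-[(4R)-2,2,5,5-tetramethyl-1,3-dioxolan-4-yl]ethyl}hept-2-enedioate, via dioxolane phosphonate 13 (not isolated)
Conditions: (i) 4 (1.5 equiv), 9 (1.2 equiv), same acridinium (3 mol %), Cs2CO3 (0.3 equiv), MeCN, 450 nm LEDs, rt, Ar; (ii) LEDs off, LiCl (2.5 equiv), DBU (2.5 equiv), then 12 (1.0 equiv) added slowly, 0 °C to rt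
Reagents that add atoms: none
Why: Proposed new method: the same one-pot photodecarboxylative Giese/HWE alkylative olefination as in step 5, in which SET oxidation of the carboxylate of 4 and CO2 loss give a primary β-oxygenated radical (the dioxolane stereocentre is not the radical carbon and stays R) that adds to 9, reduction of the adduct radical by the acridinyl radical gives phosphonate 13, and its Li-chelated anion olefinates aldehyde 12 E-selectively without touching the existing E-enoate or the furan, which never sees the excited photocatalyst; the closest known reaction types are photoredox decarboxylative Giese additions and the ionic tandem Michael/HWE of 2-phosphonoacrylates.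

Step 7
Reactants: 14 diethyl (2E,6E)-6-[3-(furan-3-yl)propylidene]-2-{2-[(4R)-2,2,5,5-tetramethyl-1,3-dioxolan-4-yl]ethyl}hept-2-enedioate
Product: 16 (2E,6E)-2-[(3R)-3,4-dihydroxy-4-methylpentyl]-6-[3-(furan-3-yl)propylidene]hept-2-enedioic acid, via diol diester 15 (not isolated)
Conditions: (i) AcOH/H2O 4:1, 45 °C, then concentrate; (ii) LiOH·H2O (6 equiv), THF/MeOH/H2O, 40 °C; 1 M HCl to pH 3 at 0 °C, EtOAc extraction
Reagents that add atoms: lithium hydroxide, [Li+].[OH-]
Why: Acid-catalysed acetonide hydrolysis followed by BAc2 saponification of both ethyl esters (which also reopens any δ-lactone formed) leaves the carbinol centre and both E-alkenes untouched, and finishing from base with cold, brief acidification protects the furan and avoids relactonisation.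

**Compound list**
1 | (3R)-3-hydroxyoxolan-2-one [(R)-α-hydroxy-γ-butyrolactone] | O[C@@H]1CCOC1=O | starting material
2 | (3R)-4-methylpentane-1,3,4-triol | CC(C)(O)[C@H](O)CCO | intermediate
3 | 2-[(4R)-2,2,5,5-tetramethyl-1,3-dioxolan-4-yl]ethan-1-ol | OCC[C@H]1OC(C)(C)OC1(C)C | intermediate
4 | 2-[(4R)-2,2,5,5-tetramethyl-1,3-dioxolan-4-yl]acetic acid | OC(=O)C[C@H]1OC(C)(C)OC1(C)C | intermediate
5 | 3-bromofuran | Brc1ccoc1 | starting material
6 | prop-2-en-1-ol (allyl alcohol) | C=CCO | starting material
7 | 3-(furan-3-yl)propanal | O=CCCc1ccoc1 | intermediate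
8 | 3,3-dimethoxypropanoic acid | COC(OC)CC(=O)O | starting material
9 | ethyl 2-(diethoxyphosphoryl)prop-2-enoate | C=C(C(=O)OCC)P(=O)(OCC)OCC | starting material
10 | ethyl 2-(diethoxyphosphoryl)-5,5-dimethoxypentanoate (racemic at C2) | CCOC(=O)C(CCC(OC)OC)P(=O)(OCC)OCC | intermediate
11 | ethyl (2E)-2-(3,3-dimethoxypropyl)-5-(furan-3-yl)pent-2-enoate | CCOC(=O)/C(CCC(OC)OC)=C/CCc1ccoc1 | intermediate
12 | ethyl (2E)-5-(furan-3-yl)-2-(3-oxopropyl)pent-2-enoate | CCOC(=O)/C(CCC=O)=C/CCc1ccoc1 | intermediate
13 | ethyl 2-(diethoxyphosphoryl)-4-[(4R)-2,2,5,5-tetramethyl-1,3-dioxolan-4-yl]butanoate (C2 epimers) | CCOC(=O)C(CC[C@H]1OC(C)(C)OC1(C)C)P(=O)(OCC)OCC | intermediate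
14 | diethyl (2E,6E)-6-[3-(furan-3-yl)propylidene]-2-{2-[(4R)-2,2,5,5-tetramethyl-1,3-dioxolan-4-yl]ethyl}hept-2-enedioate | CCOC(=O)/C(CC[C@H]1OC(C)(C)OC1(C)C)=C/CC/C(=C\CCc1ccoc1)C(=O)OCC | intermediate
15 | diethyl (2E,6E)-2-[(3R)-3,4-dihydroxy-4-methylpentyl]-6-[3-(furan-3-yl)propylidene]hept-2-enedioate | CCOC(=O)/C(CC[C@@H](O)C(C)(C)O)=C/CC/C(=C\CCc1ccoc1)C(=O)OCC | intermediate
16 | (2E,6E)-2-[(3R)-3,4-dihydroxy-4-methylpentyl]-6-[3-(furan-3-yl)propylidene]hept-2-enedioic acid | CC(C)(O)[C@H](O)CC/C(=C\CC/C(=C\CCc1ccoc1)C(=O)O)C(=O)O | target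

**Totals**
Total step count: 7. Longest linear sequence: 5 steps (1 → 2 → 3 → 4 → 14 → 16; steps 1, 2, 3, 6, 7). The furan branch (steps 4, 5, 6, 7) is 4 steps.

**Steps most likely to fail**

Step 5 (proposed new method) may fail if the reduced adduct oligomerises with 9, if the α-alkyl phosphonate olefinates sluggishly, or if E/Z is poor. The fallback uses known chemistry and sets out from 7. A Morita–Baylis–Hillman reaction with ethyl acrylate (DABCO, rt) gives ethyl 2-[3-(furan-3-yl)-1-hydroxypropyl]prop-2-enoate F1. Acetylation (Ac2O, DMAP, pyridine) gives ethyl 2-[1-(acetyloxy)-3-(furan-3-yl)propyl]prop-2-enoate F2. A known photoredox decarboxylative radical SN2′ allylation of F2 with acid 8 (photocatalyst, base, blue LEDs) then adds the radical to the CH2 terminus, and E1cB loss of acetate from the ester enolate gives the E-alkene. This comes back to the route at 11, which the acid work-up of step 5 converts to 12.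

Step 6 (proposed new method, on the most valuable substrates) carries the same risks. The fallback is ionic, known chemistry and sets out from 3. Appel iodination (I2, PPh3, imidazole, CH2Cl2) gives (4R)-4-(2-iodoethyl)-2,2,5,5-tetramethyl-1,3-dioxolane F3. F3 alkylates the sodium salt of triethyl phosphonoacetate (NaH, DMF, 60 °C), forming the bond on the other side of the same CH2 and coming back to the route at 13, now isolated. A separate LiCl/DBU olefination of 13 with 12 gives 14. This fallback makes step 3 unnecessary.

Step 4 may give low yield because 3-bromofuran is volatile and electron-rich, and the product aldehyde can undergo aldol reactions in the hot basic medium. The fallback sets out from 5. Negishi coupling with commercial [2-(1,3-dioxolan-2-yl)ethyl]zinc bromide (Pd(dppf)Cl2, THF, 50 °C) gives 3-[2-(1,3-dioxolan-2-yl)ethyl]furan F4. Mild acetal hydrolysis (1 M HCl, THF, rt) comes back to the route at 7.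

**Further compounds**
F1 | step 5 | ethyl 2-[3-(furan-3-yl)-1-hydroxypropyl]prop-2-enoate (racemic) | C=C(C(=O)OCC)C(O)CCc1ccoc1
F2 | step 5 | ethyl 2-[1-(acetyloxy)-3-(furan-3-yl)propyl]prop-2-enoate (racemic) | C=C(C(=O)OCC)C(OC(C)=O)CCc1ccoc1
F3 | step 6 | (4R)-4-(2-iodoethyl)-2,2,5,5-tetramethyl-1,3-dioxolane | ICC[C@H]1OC(C)(C)OC1(C)C
F4 | step 4 | 3-[2-(1,3-dioxolan-2-yl)ethyl]furan | C1COC(CCc2ccoc2)O1
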